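## Retrosynthetic overview

1. 16 ⇐ 15 ⇐ 14: O-acetylation and global O-debenzylation come last. Both arenes are purchased, so the oxolane (O1, C2–C5) is the only ring to be made.
2. 14 ⇐ 10 + 12: the C4 arm is cut at CH2–aryl. Hydroboration of a 4-methylene-oxolane followed by B-alkyl Suzuki–Miyaura coupling makes this bond and sets C4 (3,4-cis).
3. 10 ⇐ 8 ⇐ 4 + 5: the oxolane grows out of a cyclopropane. The C=O of aldehyde 5 is inserted into the distal C–C bond of racemic methylenecyclopropane amide 4 (3→5 ring expansion, formal (3+2)), stereoconvergently through a planar dienolate on a chiral Mg(II) centre.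
4. Enabling feature: in the oxolane, C5 is an unsubstituted CH2 on O1, C4 carries exactly one exocyclic carbon, C3 carries one carbon that may stand at the carboxyl level, and O1–C2(aryl) is a latent ArCH=O. C3–C4(=CH2)–C5 is therefore a methylenecyclopropanecarboxamide.
5. Ring order: cyclopropane (purchased in 1) → oxolane (step 2). No further ring is formed.

Key step: step 2

Assumption: methylenecyclopropane is taken as a purchasable low-boiling reagent, and the sense of induction of the Mg/bis(oxazoline) catalyst in step 2 must be fixed by correlation; the (S,S)-ligand is written, and its equally available antipode is used if the correlation demands it.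

## Route

Step 1
Reactants: 1 methylenecyclopropane; 2 diphenylcarbamoyl chloride
Product: 4 rac-2-methylidene-N,N-diphenylcyclopropane-1-carboxamide, via lithiated methylenecyclopropane 3 (not isolated)
Conditions: n-BuLi, THF, −78 → 0 °C; then cannulated into 2, THF, −78 °C → rt
Reagents that add atoms: none
Why: Allylic ring lithiation followed by C-acylation with a carbamoyl chloride, where inverse addition suppresses deprotonation of the product; the new stereocentre is racemic, which is harmless because step 2 erases it.

Step 2
Reactants: 4 rac-2-methylidene-N,N-diphenylcyclopropane-1-carboxamide; 5 3,4-bis(benzyloxy)benzaldehyde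
Product: 8 (2S,3S)-2-[3,4-bis(benzyloxy)phenyl]-4-methylidene-N,N-diphenyloxolane-3-carboxamide, via magnesium dienolate 6 (not isolated), via magnesium syn-aldolate 7 (not isolated)
Conditions: MgI2 (30 mol %), (S,S)-Ph-box (33 mol %), 4 Å MS, CH2Cl2–THF 10:1, 40 °C
Reagents that add atoms: none
Why: Proposed new method: the closest known reaction type is the MgI2-mediated ring expansion of methylenecyclopropyl N,N-diphenylamides with aryl aldehydes or N-sulfonyl aldimines to 2-aryl-4-methylene five-membered heterocycles, for which ligand-modified magnesium has been applied only to the aldimine series, so the new element is enantiocontrol with an aldehyde. Mechanism: the ligated Mg(II) binds the amide carbonyl, iodide opens the distal cyclopropane bond by SN2 at the ring CH2 (or by the degenerate SN2' at the exocyclic CH2) to the planar Z(O)-dienolate 6, its alpha-carbon adds to the Mg-bound aldehyde to give aldolate 7, and the alkoxide expels the allylic iodide, which returns MgI2. Ring closure: the three-membered carbocycle (future C3, C4, C5) is thereby enlarged by C2 and O1 of the aldehyde to the oxolane, a formal (3+2) process whose ring-closing event is a 5-exo-tet O-alkylation. Stereocontrol: the stereocentre of rac-4 is erased in 6, so both enantiomers converge; the 2,3-trans relation follows from the closed chair-like aldol transition state of the Z(O)-enolate with the aryl group equatorial (syn-aldolate) and is reinforced because the aldol step is reversible while the less crowded closure is the fast one; the absolute configuration (2S,3S) is set by the C2-symmetric ligand, which blocks one face of the Mg-bound dienolate. Selectivity needed: alpha- over gamma-attack of the dienolate and O-alkylation over acyl transfer, both secured by the tertiary diphenylamide, while the regiochemistry of ring opening is no issue because C5 is an unsubstituted CH2 and both modes of iodide attack give the same allyl iodide.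

Step 3
Reactants: 8 (2S,3S)-2-[3,4-bis(benzyloxy)phenyl]-4-methylidene-N,N-diphenyloxolane-3-carboxamide
Product: 10 [(2S,3R)-2-[3,4-bis(benzyloxy)phenyl]-4-methylideneoxolan-3-yl]methanol, via oxolane-3-carbaldehyde 9 (not isolated)
Conditions: 8 added to LiAlH4, THF, 0 °C → rt; aqueous NaOH work-up
Reagents that add atoms: none
Why: Hydride reduction of an N,N-diaryl amide with C–N cleavage: the nitrogen lone pair is tied up in two phenyl rings, so the tetrahedral adduct expels diphenylamide rather than oxygen, and aldehyde 9 is reduced by the excess hydride before its allylic alpha-proton can be removed, so C2 and C3 are retained.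

Step 4
Reactants: 11 4-bromo-2-methoxyphenol
Product: 12 1-(benzyloxy)-4-bromo-2-methoxybenzene
Conditions: BnBr, K2CO3, DMF, rt
Reagents that add atoms: benzyl bromide, BrCc1ccccc1
Why: Williamson ether synthesis on a phenol; no stereocentre is involved.

Step 5
Reactants: 10 [(2S,3R)-2-[3,4-bis(benzyloxy)phenyl]-4-methylideneoxolan-3-yl]methanol; 12 1-(benzyloxy)-4-bromo-2-methoxybenzene
Product: 14 [(2S,3R,4R)-2-[3,4-bis(benzyloxy)phenyl]-4-{[4-(benzyloxy)-3-methoxyphenyl]methyl}oxolan-3-yl]methanol, via bis(9-BBN) adduct 13 (not isolated)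
Conditions: 9-BBN-H (2.5 equiv), THF, 0 °C → rt; then 12, Pd(OAc)2, SPhos, aq K3PO4, THF, 60 °C
Reagents that add atoms: none
Why: Hydroboration then B-alkyl Suzuki–Miyaura coupling: 9-BBN first caps the hydroxyl as a bulky borinate, then places boron on the terminal alkene carbon and delivers H to C4 from the ring face opposite the adjacent C3 CH2O–B arm, so the new CH2 branch ends up cis to that arm (4R), and the primary alkylborane couples with 12 without touching a stereocentre.

Step 6
Reactants: 14 [(2S,3R,4R)-2-[3,4-bis(benzyloxy)phenyl]-4-{[4-(benzyloxy)-3-methoxyphenyl]methyl}oxolan-3-yl]methanol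
Product: 15 [(2S,3R,4R)-2-[3,4-bis(benzyloxy)phenyl]-4-{[4-(benzyloxy)-3-methoxyphenyl]methyl}oxolan-3-yl]methyl acetate
Conditions: Ac2O, pyridine, DMAP (cat.), CH2Cl2, 0 °C → rt
Reagents that add atoms: acetic anhydride, CC(=O)OC(C)=O
Why: Standard O-acylation of the only free hydroxyl group; no stereocentre is touched.

Step 7
Reactants: 15 [(2S,3R,4R)-2-[3,4-bis(benzyloxy)phenyl]-4-{[4-(benzyloxy)-3-methoxyphenyl]methyl}oxolan-3-yl]methyl acetate
Product: 16 [(2S,3R,4R)-2-(3,4-dihydroxyphenyl)-4-[(4-hydroxy-3-methoxyphenyl)methyl]oxolan-3-yl]methyl acetate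
Conditions: H2 (1 atm), 10% Pd/C, EtOAc, rt, stopped after uptake of 3 equiv; work-up under argon
Reagents that add atoms: none
Why: Catalytic hydrogenolysis of three aryl benzyl ethers, which in a neutral aprotic solvent should be cleaved much faster than the cyclic secondary benzylic C2–O1 bond; acetate and stereocentres are untouched.

## Compound list

1 | methylenecyclopropane | C=C1CC1 | starting material
2 | diphenylcarbamoyl chloride | O=C(Cl)N(c1ccccc1)c1ccccc1 | starting material
3 | (2-methylidenecyclopropyl)lithium | [Li]C1CC1=C | intermediate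
4 | rac-2-methylidene-N,N-diphenylcyclopropane-1-carboxamide (racemate) | C=C1CC1C(=O)N(c1ccccc1)c1ccccc1 | intermediate
5 | 3,4-bis(benzyloxy)benzaldehyde | O=Cc1ccc(OCc2ccccc2)c(OCc2ccccc2)c1 | starting material
6 | iodomagnesium (1Z)-1-(diphenylamino)-3-(iodomethyl)buta-1,3-dien-1-olate | C=C(CI)/C=C(\O[Mg]I)N(c1ccccc1)c1ccccc1 | intermediate
7 | iodomagnesium alkoxide of (2S,3S)-3-[3,4-bis(benzyloxy)phenyl]-3-hydroxy-2-(3-iodoprop-1-en-2-yl)-N,N-diphenylpropanamide (syn-aldolate) | I[Mg]O[C@H](c1ccc(OCc2ccccc2)c(OCc2ccccc2)c1)[C@H](C(=C)CI)C(=O)N(c1ccccc1)c1ccccc1 | intermediate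
8 | (2S,3S)-2-[3,4-bis(benzyloxy)phenyl]-4-methylidene-N,N-diphenyloxolane-3-carboxamide (2,3-trans) | C=C1CO[C@H](c2ccc(OCc3ccccc3)c(OCc3ccccc3)c2)[C@H]1C(=O)N(c1ccccc1)c1ccccc1 | intermediate
9 | (2S,3S)-2-[3,4-bis(benzyloxy)phenyl]-4-methylideneoxolane-3-carbaldehyde | C=C1CO[C@H](c2ccc(OCc3ccccc3)c(OCc3ccccc3)c2)[C@H]1C=O | intermediate
10 | [(2S,3R)-2-[3,4-bis(benzyloxy)phenyl]-4-methylideneoxolan-3-yl]methanol | C=C1CO[C@H](c2ccc(OCc3ccccc3)c(OCc3ccccc3)c2)[C@H]1CO | intermediate
11 | 4-bromo-2-methoxyphenol | COc1cc(Br)ccc1O | starting material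
12 | 1-(benzyloxy)-4-bromo-2-methoxybenzene | COc1cc(Br)ccc1OCc1ccccc1 | intermediate
13 | (2S,3R,4R)-2-[3,4-bis(benzyloxy)phenyl]-4-[(9-borabicyclo[3.3.1]nonan-9-yl)methyl]-3-{[(9-borabicyclo[3.3.1]nonan-9-yl)oxy]methyl}oxolane | B1(C2CCCC1CCC2)C[C@H]3CO[C@H](c4ccc(OCc5ccccc5)c(OCc5ccccc5)c4)[C@H]3COB6C7CCCC6CCC7 | intermediate
14 | [(2S,3R,4R)-2-[3,4-bis(benzyloxy)phenyl]-4-{[4-(benzyloxy)-3-methoxyphenyl]methyl}oxolan-3-yl]methanol | COc1cc(C[C@H]2CO[C@H](c3ccc(OCc4ccccc4)c(OCc4ccccc4)c3)[C@H]2CO)ccc1OCc1ccccc1 | intermediate
15 | [(2S,3R,4R)-2-[3,4-bis(benzyloxy)phenyl]-4-{[4-(benzyloxy)-3-methoxyphenyl]methyl}oxolan-3-yl]methyl acetate | COc1cc(C[C@H]2CO[C@H](c3ccc(OCc4ccccc4)c(OCc4ccccc4)c3)[C@H]2COC(C)=O)ccc1OCc1ccccc1 | intermediate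
16 | [(2S,3R,4R)-2-(3,4-dihydroxyphenyl)-4-[(4-hydroxy-3-methoxyphenyl)methyl]oxolan-3-yl]methyl acetate | COc1cc(C[C@H]2CO[C@H](c3ccc(O)c(O)c3)[C@H]2COC(C)=O)ccc1O | target

Total step count: 7. Longest linear sequence: 6 (steps 1, 2, 3, 5, 6, 7, from methylenecyclopropane).

## Steps most likely to fail

**Step 2 (bears the label).**
- What may go wrong: enantiofacial discrimination at the ligated magnesium may be insufficient at the temperature that iodide ring opening needs. A background reaction through ligand-free MgI2 may erode it further. The aldol addition to the electron-rich aldehyde may be sluggish.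
- Fallback with known chemistry, setting out from 4 and 5: the ligand-free ring expansion is run with stoichiometric MgI2 in refluxing THF. This gives the racemic trans-configured 2-[3,4-bis(benzyloxy)phenyl]-4-methylidene-N,N-diphenyloxolane-3-carboxamide F1.
- F1 is resolved by preparative supercritical-fluid chromatography on a polysaccharide chiral stationary phase. The (2S,3S)-enantiomer is 8, where the route is rejoined. The ring expansion is kept, and catalyst control is replaced by resolution.

**Step 5.**
- What may go wrong: the facial selectivity of borane addition may be poor, because the C2 aryl group sits on the face that has to be attacked. Protodeboronation may compete during the coupling.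
- Fallback, setting out from 10: substrate control is replaced by catalyst control. Copper hydride-catalysed hydroboration is run with excess pinacolborane, CuCl, KOt-Bu and the matched antipode of DTBM-Segphos in toluene at rt.
- This first gives the C,O-diborylated oxolane F2. Aqueous work-up converts it into the isolable [(2S,3R,4R)-2-[3,4-bis(benzyloxy)phenyl]-4-[(4,4,5,5-tetramethyl-1,3,2-dioxaborolan-2-yl)methyl]oxolan-3-yl]methanol F3, from which any C4 epimer can be removed by chromatography.
- Suzuki–Miyaura coupling of this primary alkyl boronate with 12 (Pd2(dba)3, RuPhos, NaOt-Bu, toluene–H2O, 80 °C) comes back to the route at 14.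

**Step 7.**
- What may go wrong: over-reduction, that is, hydrogenolytic opening of the benzylic C2–O1 bond once the para-phenol is free. The liberated catechol may also be oxidised in air.
- Fallback, setting out from 15: the reductive cleavage is replaced by a Lewis acid dealkylation with a cation scavenger (BCl3, pentamethylbenzene, CH2Cl2, −78 °C, quenched cold with CHCl3–MeOH). This should remove aryl benzyl ethers within minutes while the acetate, the methyl ether and the oxolane are left alone at that temperature. It comes back to the route at 16.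

## Further compounds

F1 | step 2 | (±)-trans-2-[3,4-bis(benzyloxy)phenyl]-4-methylidene-N,N-diphenyloxolane-3-carboxamide (racemate, both enantiomers written) | C=C1CO[C@H](c2ccc(OCc3ccccc3)c(OCc3ccccc3)c2)[C@H]1C(=O)N(c1ccccc1)c1ccccc1.C=C1CO[C@@H](c2ccc(OCc3ccccc3)c(OCc3ccccc3)c2)[C@@H]1C(=O)N(c1ccccc1)c1ccccc1
F2 | step 5 | (2S,3R,4R)-2-[3,4-bis(benzyloxy)phenyl]-4-[(4,4,5,5-tetramethyl-1,3,2-dioxaborolan-2-yl)methyl]-3-{[(4,4,5,5-tetramethyl-1,3,2-dioxaborolan-2-yl)oxy]methyl}oxolane | CC1(C)OB(C[C@H]2CO[C@H](c3ccc(OCc4ccccc4)c(OCc4ccccc4)c3)[C@H]2COB2OC(C)(C)C(C)(C)O2)OC1(C)C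
F3 | step 5 | [(2S,3R,4R)-2-[3,4-bis(benzyloxy)phenyl]-4-[(4,4,5,5-tetramethyl-1,3,2-dioxaborolan-2-yl)methyl]oxolan-3-yl]methanol | CC1(C)OB(C[C@H]2CO[C@H](c3ccc(OCc4ccccc4)c(OCc4ccccc4)c3)[C@H]2CO)OC1(C)C
F0 | step 7 | none | none
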